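## Structural features

The target is a 6H-isochromene-6,8(7H)-dione (an azaphilone). A pyran ring (O2, C1, C3, C4, C4a, C8a) is fused through C4a–C8a to carbocyclic ring A (C4a, C5, C6, C7, C8, C8a). The two rings share one cross-conjugated push-pull system, O2–C1=C8a–C8=O and O2–C3=C4–C4a=C5–C6=O. C3 carries an (E)-3-oxoprop-1-enyl chain. C7 carries a methyl group and the ester oxygen of orsellinic acid, and it is the only stereocentre: (R), fully substituted and flanked by both ring ketones, so only absolute configuration has to be controlled. The fragile groups are the electrophilic pyran carbons C1 and C3 (amines and hydroxide attack them), the enal, the 2-acyloxy-1,3-diketone (retro-Claisen cleavage by alkoxides) and the electron-rich resorcinol. The real difficulty is to obtain C7 as one enantiomer while it bears a doubly ortho-substituted aroyloxy group between two carbonyls, without having to acylate a hindered tertiary ketol late in the synthesis. The key step exploits the fact that C6–C7–C8 is a 2-acyloxy-2-methylmalonyl unit whose carbonyl carbons are bonded to C5 and C8a, which are the exocyclic carbon and a ring β-carbon of a 4-methylidene-4H-pyran. Because the two malonyl arms end at different carbons, the configuration of C7 can be stored in a malonic half-ester.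

## Logic of the disconnections

**21 to 19.** No skeletal bond is cut. The two phenolic O–H bonds are traded for O–Si bonds and the aldehyde C=O for two C–OMe bonds. Free phenols would be acylated by an acid chloride, and a free enal would neither survive a carbonyl methylenation nor leave C5 nucleophilic. The gain is that all three masks fall in one acidic operation. The demand is that the unmasking be acidic and free of nucleophilic base, because C1 and the 1,3-diketone of 21 tolerate neither.

**19 to 17 and 8.** The bonds C5–C6 and C8–C8a are cut, which removes ring A in one stroke. C5 and C8a are the two carbons of 17 with enol-ether β-character, and C6 and C8 are both acyl carbons, so the polarity is natural. The gain is convergence: 8 carries the stereocentre and the complete ester, 17 is achiral, and no redox change or late esterification is needed. The demand is threefold: the two acyl groups of 8 must react in a fixed order (the chloride arm at C5 first), the second acylation must choose C8a over C4, and C7 must stay untouched.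

**17 to 16.** The C4a=C5 double bond is cut back to a ring carbonyl. A 4-methylidenepyran is too sensitive to carry through several steps, whereas the pyranone is robust. The demand is a methylenation that is neither acidic (acetal, dienol ether) nor strongly nucleophilic.

**16 to 12 and 13.** The side-chain C=C bond is cut in the aldol sense. The ring methyl of 12 is vinylogously acidic and 13 already carries the masked aldehyde. The gain is two small pieces. The demand is reaction at the exocyclic carbon of the dienolate and (E) geometry on elimination.

**12 to 9 and 10.** The C–C bond between the methyl carbon of 9 and the acyl carbon of 10 is cut, together with the ring O–C bond formed when the enol oxygen displaces the amine. The demand is C-acylation at the methyl group of 9.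

**8 to 7 to 6.** The C–Cl bond is exchanged for C–OH, then one carboxyl O–H for O–Et. The stereocentre of 7 disappears in 6, whose two ester arms are enantiotopic. The gain is that chirality comes from a catalyst acting on a symmetric diester. The demand is enantiotopic-group-selective hydrolysis of the pro-S ester, followed by neutral activation of the acid.

**6 to 3 and 4.** The C7–O bond is cut. Alkylating the carboxylate avoids any attack at the hindered acyl carbon of a 2,6-disubstituted benzoic acid. The demand is that substitution at the tertiary, doubly activated carbon of 4 beat elimination.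

**3 to 1.** Two O–Si bonds are cut. Free phenols would compete as nucleophiles towards 4 and later towards the acid chloride of 8.

## Other disconnections considered

**Alternative 1:** The cut is the C7–C8 bond of ring A, followed one step later by the C7–O acyl bond.

- Forward key step: the keto aldehyde 6-[(E)-3,3-dimethoxyprop-1-enyl]-4-(2,3-dioxobutylidene)-4H-pyran-3-carbaldehyde A2 is treated with a chiral triazolium-derived carbene. The aldehyde on C8a becomes an acyl-anion equivalent and adds to the acetyl carbonyl. This closes ring A and creates C7 as a tertiary carbinol in (R)-7-hydroxy-3-[(E)-3,3-dimethoxyprop-1-enyl]-7-methyl-6H-isochromene-6,8(7H)-dione A1.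
- In its favour: intramolecular aldehyde–ketone benzoin closure to six-membered ketols is an established catalytic, enantioselective reaction class. On mechanistic precedent for the ring closure, and on setting the stereocentre in the ring-forming event with a small-molecule catalyst, this alternative is the better of the two.
- Against it here: the aldehyde of A2 is a vinylogous formate and a reluctant partner for the carbene. The electrophilic C1 can capture the carbene. The conjugated C6 carbonyl offers a competing five-membered closure. A2, with its 1,2-diketone, is harder to assemble than 17 and 8.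
- The main structural drawback: A1 is a hindered tertiary ketol that must then be acylated with the 2,6-disubstituted acid 3, a slow esterification during which retro-benzoin or ketol rearrangement would threaten C7. The chosen plan makes that ester bond at the outset by a carboxylate alkylation.
- Step economy: precursor assembly, closure, esterification and unmasking should come out several steps longer than the nine of the chosen plan.

**Alternative 2:** The cuts are C8a–C1 and C1–O2, with C1 coming from an orthoformate ester.

- Forward key step: the precursor is the rapidly tautomerising vinylogous acid 2-hydroxy-1-methyl-6-oxo-4-[(E)-5-(tert-butyldiphenylsilyloxy)-2-oxopent-3-enyl]cyclohexa-2,4-dien-1-yl 2,4-bis(methoxymethoxy)-6-methylbenzoate A4, in which the two nucleophilic ring carbons are enantiotopic. A chiral phosphoric acid is to direct the one-carbon electrophile to one of them, and the side-chain ketone oxygen then closes the pyran. The product is (7R)-3-[(E)-3-(tert-butyldiphenylsilyloxy)prop-1-enyl]-7-methyl-6,8-dioxo-7,8-dihydro-6H-isochromen-7-yl 2,4-bis(methoxymethoxy)-6-methylbenzoate A3.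
- In its favour: the bond-forming event (enol carbon plus alkoxycarbenium ion, then O-closure) has conventional polarity and is a classical way to build this pyran ring. In plausibility of bond formation it is at least the equal of the chosen key step. It is also catalytic in the chiral agent.
- Against it here: the stereocentre lies three bonds from the reacting carbon, with its methyl and acyloxy groups out of the plane of attack, so discrimination between C8a and C5 is a demanding remote induction. An uncatalysed acid pathway would give racemate. The side-chain methylene is a further nucleophilic site. The acidic orthoformate medium endangers the methoxymethyl ethers. A4 itself requires an oxidative dearomatisation that installs a hindered aroyloxy group.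
- Step economy: after the key step three operations remain (desilylation, allylic oxidation to the enal, removal of two acetal protecting groups), against one in the chosen plan.
- Stereocontrol: the chosen plan relies on a hydrolase acting directly at the prochiral centre, which is a closer and better-understood recognition problem, though it too needs screening.

**Alternative 3:** The cuts are two C–C bonds of the orsellinate benzene ring.

- Forward key step: the alkynoate (7R)-3-[(E)-3,3-dimethoxyprop-1-enyl]-7-methyl-6,8-dioxo-7,8-dihydro-6H-isochromen-7-yl but-2-ynoate A6 undergoes a Diels–Alder reaction with 1,1,3-tris(trimethylsilyloxy)buta-1,3-diene A7. Loss of silanol aromatises the adduct to (7R)-3-[(E)-3,3-dimethoxyprop-1-enyl]-7-methyl-6,8-dioxo-7,8-dihydro-6H-isochromen-7-yl 2,4-dihydroxy-6-methylbenzoate A5.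
- In its favour: the difficult union of a tertiary ketol with a 2,6-disubstituted benzoic acid is replaced by acylation with a small linear alkynoic acid. The diene–ynoate regiochemistry matches the orsellinate pattern. No phenol protecting groups are needed, and A5 requires only acetal hydrolysis. In the end-game this alternative equals the chosen plan in step count and is better in protecting-group economy.
- Against it here: it does not address ring A or C7. The enantiopure alcohol A1 must still come from another key step, so the total is longer.
- Mechanistically, a β-methyl ynoate is a sluggish dienophile that needs heating, while the core of A6 offers the ketene-acetal diene faster outlets: conjugate addition at C1 and at the C4a=C5 enone, and aldol-type addition to C6 or C8. Chemoselectivity is therefore doubtful, whereas the chosen key step uses the nucleophilicity of the pyran instead of fighting its electrophilicity.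

Key step: step 8

Assumption: pig liver esterase is taken to hydrolyse the pro-S ethoxycarbonyl group of 6, which gives (R)-7; if the enzyme prefers the other arm, the resolution described under step 3 supplies the same half-ester.

Remark on the structures: the descriptor changes along the route ((R) in 7, (S) in 8, (R) in 18 to 21) while the spatial arrangement at the quaternary carbon never changes; only the CIP ranks of the two carbonyl arms swap.

Remark on the precursor: 17 is an acid-sensitive dienol ether and is therefore made and consumed as a solution, and a trialkylamine replaces a weakly basic pyridine in the key step so that 17 is not parked as its pyrylium salt.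

## Route

Step 1
Reactants: 1 orsellinic acid (2,4-dihydroxy-6-methylbenzoic acid)
Product: 3 2,4-bis(tert-butyldimethylsilyloxy)-6-methylbenzoic acid, via tris-silylated orsellinate 2 (not isolated)
Conditions: TBSCl (3.5 equiv), imidazole, DMF, rt; then AcOH/THF/H2O, rt
Reagents that add atoms: tert-butyldimethylsilyl chloride, CC(C)(C)[Si](C)(C)Cl
Why: Exhaustive O-silylation followed by selective solvolysis of the far more labile silyl ester is the standard protection of a hydroxybenzoic acid; aryl silyl ethers survive dilute acetic acid, and the mild temperature avoids decarboxylation of the electron-rich acid.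

Step 2
Reactants: 3 2,4-bis(tert-butyldimethylsilyloxy)-6-methylbenzoic acid; 4 diethyl 2-bromo-2-methylmalonate
Product: 6 diethyl 2-{[2,4-bis(tert-butyldimethylsilyloxy)-6-methylbenzoyl]oxy}-2-methylpropanedioate, via caesium carboxylate 5 (not isolated)
Conditions: Cs2CO3 (0.5 equiv), DMF, rt; then 4 (1.2 equiv), 40 °C
Reagents that add atoms: none
Why: Carboxylate O-alkylation (SN2 at the tertiary carbon activated by two ester groups) is the usual way to esterify a 2,6-disubstituted benzoic acid because the hindered acyl carbon is never attacked; the product is achiral with two enantiotopic ester arms.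

Step 3
Reactants: 6 diethyl 2-{[2,4-bis(tert-butyldimethylsilyloxy)-6-methylbenzoyl]oxy}-2-methylpropanedioate
Product: 7 (2R)-2-{[2,4-bis(tert-butyldimethylsilyloxy)-6-methylbenzoyl]oxy}-3-ethoxy-2-methyl-3-oxopropanoic acid
Conditions: pig liver esterase, 0.2 M phosphate buffer pH 7.5/DMSO (85:15), 30 °C; then citric acid to pH 3
Reagents that add atoms: water, O
Why: Enzymatic desymmetrisation of a prochiral 2,2-disubstituted malonate diester: the carboxylesterase hydrolyses one enantiotopic (pro-S) ester and thereby sets the configuration of the future C7; the half-ester carboxylate is not a substrate for a second hydrolysis and the hindered tertiary aryl ester is not accepted.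

Step 4
Reactants: 7 (2R)-2-{[2,4-bis(tert-butyldimethylsilyloxy)-6-methylbenzoyl]oxy}-3-ethoxy-2-methyl-3-oxopropanoic acid
Product: 8 ethyl (2S)-2-{[2,4-bis(tert-butyldimethylsilyloxy)-6-methylbenzoyl]oxy}-3-chloro-2-methyl-3-oxopropanoate
Conditions: 1-chloro-N,N,2-trimethylprop-1-en-1-amine (1.2 equiv), CH2Cl2, 0 °C to rt; evaporate, use crude
Reagents that add atoms: 1-chloro-N,N,2-trimethylprop-1-en-1-amine, CC(C)=C(Cl)N(C)C
Why: Acid chloride formation with an α-chloroenamine proceeds under neutral conditions without HCl, so silyl ethers and the tertiary ester are untouched and decarboxylation of the half-acid is avoided; the quaternary centre has no α-hydrogen and cannot epimerise.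

Step 5
Reactants: 9 (E)-4-(dimethylamino)but-3-en-2-one; 10 acetyl chloride
Product: 12 2-methyl-4H-pyran-4-one, via diketo enamine 11 (not isolated)
Conditions: LiN(SiMe3)2 (2 equiv), THF, −78 °C; then 10 (1 equiv); then CF3CO2H, rt
Reagents that add atoms: none
Why: The kinetic lithium enolate of the vinylogous amide is C-acylated (Claisen-type) to a 1,3-diketone; on acidification its enol oxygen adds to the enaminone β-carbon and expels dimethylamine (addition–elimination), a known γ-pyrone synthesis.

Step 6
Reactants: 12 2-methyl-4H-pyran-4-one; 13 2,2-dimethoxyacetaldehyde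
Product: 16 2-[(E)-3,3-dimethoxyprop-1-enyl]-4H-pyran-4-one, via aldol adduct 14 (not isolated), via aldol mesylate 15 (not isolated)
Conditions: LiN(SiMe3)2, THF, −78 °C; then anhydrous 13 (distilled from the commercial aqueous solution); then MsCl, −78 to 0 °C; then DBU, rt
Reagents that add atoms: none
Why: The 2-methyl group of a γ-pyrone is vinylogously acidic and its lithium dienolate adds to the aldehyde through the exocyclic carbon (vinylogous aldol addition); mesylation and E1cB elimination give the conjugated, thermodynamically preferred (E)-alkene.

Step 7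
Reactants: 16 2-[(E)-3,3-dimethoxyprop-1-enyl]-4H-pyran-4-one
Product: 17 2-[(E)-3,3-dimethoxyprop-1-enyl]-4-methylidene-4H-pyran
Conditions: Cp2TiMe2 (2.5 equiv), toluene/THF, 65 °C, dark; pentane, filtration through basic alumina under Ar; solution used at once
Reagents that add atoms: dimethyltitanocene Cp2TiMe2, C[Ti](C)(C1C=CC=C1)C1C=CC=C1
Why: Petasis methylenation: thermally generated Cp2Ti=CH2 converts the vinylogous ester carbonyl into the exocyclic alkene by [2+2] cycloaddition and cycloreversion under non-acidic, non-basic conditions that spare the acetal and the acid-sensitive product.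

Step 8
Reactants: 17 2-[(E)-3,3-dimethoxyprop-1-enyl]-4-methylidene-4H-pyran; 8 ethyl (2S)-2-{[2,4-bis(tert-butyldimethylsilyloxy)-6-methylbenzoyl]oxy}-3-chloro-2-methyl-3-oxopropanoate
Product: 19 (7R)-3-[(E)-3,3-dimethoxyprop-1-enyl]-7-methyl-6,8-dioxo-7,8-dihydro-6H-isochromen-7-yl 2,4-bis(tert-butyldimethylsilyloxy)-6-methylbenzoate, via pyranylidene keto ester 18 (not isolated)
Conditions: 17 (1.2 equiv), iPr2NEt (3 equiv), 4 Å MS, CH2Cl2, slow addition of 8, −78 to 0 °C; then MgBr2·OEt2 (2 equiv), 0 to 35 °C
Reagents that add atoms: none
Why: Proposed new method: the exocyclic carbon C5 of 17, the most nucleophilic site because attack there creates an aromatic pyrylium ion, adds to the acid chloride of 8, and the amine removes the now acidic C5 proton to give the push-pull pyranylidene ketone 18, which is the known C-acylation of 4-methylpyrylium anhydrobases. MgBr2 then chelates the β-keto ester of 18, and C8a, the γ-carbon of the O2–C1=C8a–C4a=C5–C6=O dienone, attacks the activated ester carbonyl in a 6-(enolexo)-exo-trig closure; loss of the C8a proton and of ethoxide completes ring A. Reversible addition of bromide to C1 of the magnesium-bound, pyrylium-like chelate would turn C8a into the terminus of a magnesium dienolate, as in magnesium halide halo-aldol reactions, and is the pathway expected to carry the acylation if the neutral dienol ether is too weak a nucleophile. The closest known reactions are the double C-acylation of enol ethers by malonyl dichlorides ([3+3] annulation to cyclohexane-1,3-diones) and MgBr2/amine-promoted C-acylations. No stereocentre is formed: C7 is quaternary, cannot enolise, and its configuration, fixed by the hydrolase in step 3, is transferred because the chloride arm becomes C6 and the ester arm C8. The step needs three selectivities: chloride before ester (reactivity gap of the two acyl groups), C5 before any ring carbon (aromatisation on attack), and C8a over C4 in the closure (C4 is flanked by the side chain on C3, and a halide relay would enter at the unsubstituted C1), while closure from C5 itself would give a four-membered ring. Slow addition of 8 to a slight excess of 17 suppresses a second acylation of 18 at C5.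

Step 9
Reactants: 19 (7R)-3-[(E)-3,3-dimethoxyprop-1-enyl]-7-methyl-6,8-dioxo-7,8-dihydro-6H-isochromen-7-yl 2,4-bis(tert-butyldimethylsilyloxy)-6-methylbenzoate
Product: 21 (7R)-7-methyl-6,8-dioxo-3-[(E)-3-oxoprop-1-enyl]-7,8-dihydro-6H-isochromen-7-yl 2,4-dihydroxy-6-methylbenzoate (the target), via silylated enal 20 (not isolated)
Conditions: 48% aq. HF, MeCN, 0 °C to rt
Reagents that add atoms: water, O
Why: Aqueous acid first hydrolyses the allylic dimethyl acetal through a stabilised oxocarbenium ion, and HF then cleaves both aryl silyl ethers by Si–F bond formation; the acid-stable pyranodienone, the hindered tertiary ester and quaternary C7 are unaffected, and basic fluoride, which would expose C1 to nucleophiles, is avoided.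

## Compound list

1 | orsellinic acid (2,4-dihydroxy-6-methylbenzoic acid) | Cc1cc(O)cc(O)c1C(=O)O | starting material
2 | tert-butyldimethylsilyl 2,4-bis(tert-butyldimethylsilyloxy)-6-methylbenzoate | Cc1cc(O[Si](C)(C)C(C)(C)C)cc(O[Si](C)(C)C(C)(C)C)c1C(=O)O[Si](C)(C)C(C)(C)C | intermediate (not isolated)
3 | 2,4-bis(tert-butyldimethylsilyloxy)-6-methylbenzoic acid | Cc1cc(O[Si](C)(C)C(C)(C)C)cc(O[Si](C)(C)C(C)(C)C)c1C(=O)O | intermediate
4 | diethyl 2-bromo-2-methylmalonate | CCOC(=O)C(C)(Br)C(=O)OCC | starting material
5 | caesium 2,4-bis(tert-butyldimethylsilyloxy)-6-methylbenzoate | Cc1cc(O[Si](C)(C)C(C)(C)C)cc(O[Si](C)(C)C(C)(C)C)c1C(=O)[O-].[Cs+] | intermediate (not isolated)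
6 | diethyl 2-{[2,4-bis(tert-butyldimethylsilyloxy)-6-methylbenzoyl]oxy}-2-methylpropanedioate | CCOC(=O)C(C)(OC(=O)c1c(C)cc(O[Si](C)(C)C(C)(C)C)cc1O[Si](C)(C)C(C)(C)C)C(=O)OCC | intermediate
7 | (2R)-2-{[2,4-bis(tert-butyldimethylsilyloxy)-6-methylbenzoyl]oxy}-3-ethoxy-2-methyl-3-oxopropanoic acid | CCOC(=O)[C@](C)(OC(=O)c1c(C)cc(O[Si](C)(C)C(C)(C)C)cc1O[Si](C)(C)C(C)(C)C)C(=O)O | intermediate
8 | ethyl (2S)-2-{[2,4-bis(tert-butyldimethylsilyloxy)-6-methylbenzoyl]oxy}-3-chloro-2-methyl-3-oxopropanoate | CCOC(=O)[C@](C)(OC(=O)c1c(C)cc(O[Si](C)(C)C(C)(C)C)cc1O[Si](C)(C)C(C)(C)C)C(=O)Cl | intermediate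
9 | (E)-4-(dimethylamino)but-3-en-2-one | CN(C)/C=C/C(C)=O | starting material
10 | acetyl chloride | CC(=O)Cl | starting material
11 | (E)-1-(dimethylamino)hex-1-ene-3,5-dione (present as its lithium enolate) | CN(C)/C=C/C(=O)CC(C)=O | intermediate (not isolated)
12 | 2-methyl-4H-pyran-4-one | CC1=CC(=O)C=CO1 | intermediate
13 | 2,2-dimethoxyacetaldehyde | COC(OC)C=O | starting material
14 | 2-(2-hydroxy-3,3-dimethoxypropyl)-4H-pyran-4-one (racemic, present as lithium alkoxide) | COC(OC)C(O)CC1=CC(=O)C=CO1 | intermediate (not isolated)
15 | 1,1-dimethoxy-3-(4-oxo-4H-pyran-2-yl)propan-2-yl methanesulfonate (racemic) | COC(OC)C(OS(C)(=O)=O)CC1=CC(=O)C=CO1 | intermediate (not isolated)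
16 | 2-[(E)-3,3-dimethoxyprop-1-enyl]-4H-pyran-4-one | COC(OC)/C=C/C1=CC(=O)C=CO1 | intermediate
17 | 2-[(E)-3,3-dimethoxyprop-1-enyl]-4-methylidene-4H-pyran | C=C1C=COC(/C=C/C(OC)OC)=C1 | intermediate
18 | ethyl (2R)-2-{[2,4-bis(tert-butyldimethylsilyloxy)-6-methylbenzoyl]oxy}-4-{2-[(E)-3,3-dimethoxyprop-1-enyl]-4H-pyran-4-ylidene}-2-methyl-3-oxobutanoate | CCOC(=O)[C@](C)(OC(=O)c1c(C)cc(O[Si](C)(C)C(C)(C)C)cc1O[Si](C)(C)C(C)(C)C)C(=O)C=C1C=COC(/C=C/C(OC)OC)=C1 | intermediate (not isolated)
19 | (7R)-3-[(E)-3,3-dimethoxyprop-1-enyl]-7-methyl-6,8-dioxo-7,8-dihydro-6H-isochromen-7-yl 2,4-bis(tert-butyldimethylsilyloxy)-6-methylbenzoate | Cc1cc(O[Si](C)(C)C(C)(C)C)cc(O[Si](C)(C)C(C)(C)C)c1C(=O)O[C@]1(C)C(=O)C=C2C=C(/C=C/C(OC)OC)OC=C2C1=O | intermediate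
20 | (7R)-7-methyl-6,8-dioxo-3-[(E)-3-oxoprop-1-enyl]-7,8-dihydro-6H-isochromen-7-yl 2,4-bis(tert-butyldimethylsilyloxy)-6-methylbenzoate | Cc1cc(O[Si](C)(C)C(C)(C)C)cc(O[Si](C)(C)C(C)(C)C)c1C(=O)O[C@]1(C)C(=O)C=C2C=C(/C=C/C=O)OC=C2C1=O | intermediate (not isolated)
21 | (7R)-7-methyl-6,8-dioxo-3-[(E)-3-oxoprop-1-enyl]-7,8-dihydro-6H-isochromen-7-yl 2,4-dihydroxy-6-methylbenzoate | Cc1cc(O)cc(O)c1C(=O)O[C@]1(C)C(=O)C=C2C=C(/C=C/C=O)OC=C2C1=O | target

## Step count and risks

Total step count: 9. Longest linear sequence: 6 steps (steps 1, 2, 3, 4, 8, 9); the pyran branch (steps 5, 6, 7) joins at step 8.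

**Step 8 (key step).**
- What may go wrong: the second acylation may stall at the stage of 18, because a neutral dienol-ether carbon is a weak nucleophile towards an ethyl ester. Closure at C4 instead of C8a, ionisation of the allylic acetal by the Lewis acid, and a second intermolecular acylation at C5 are the other likely failures.
- Fallback (sets out from 9, returns at 19): the C8a–H of the pyran partner is replaced by an iodine handle, so that the second bond is made by halogen–magnesium exchange and intramolecular acylation (Parham-type cyclisation), both known reaction types.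
 - Iodination of 9 at its α-carbon with N-iodosuccinimide would give (Z)-4-(dimethylamino)-3-iodobut-3-en-2-one F1.
 - Acetylation and acid cyclisation as in step 5 would give 5-iodo-2-methyl-4H-pyran-4-one F2, with iodine on the carbon that becomes C8a.
 - The condensation of step 6 with 13 would give 2-[(E)-3,3-dimethoxyprop-1-enyl]-5-iodo-4H-pyran-4-one F3.
 - The methylenation of step 7 would give 2-[(E)-3,3-dimethoxyprop-1-enyl]-5-iodo-4-methylidene-4H-pyran F4.
 - C-acylation of F4 with 8 (iPr2NEt, CH2Cl2) would give ethyl (2R)-2-{[2,4-bis(tert-butyldimethylsilyloxy)-6-methylbenzoyl]oxy}-4-{2-[(E)-3,3-dimethoxyprop-1-enyl]-5-iodo-4H-pyran-4-ylidene}-2-methyl-3-oxobutanoate F5, which is isolated.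
 - iPrMgCl·LiCl (THF, −40 °C) would then exchange the alkenyl iodide, and the alkenylmagnesium at C8a would attack the ethyl ester to give 19.
 - The iodine also fixes the regiochemistry of the closure.

**Step 3.**
- What may go wrong: the bulky, lipophilic diester may be poorly accepted by the enzyme; the enantiotopic-group selectivity may be low or opposite; aryl silyl groups may be slowly lost in buffer.
- Fallback (sets out from 6, returns at 7): Me3SnOH (1,2-dichloroethane, 60 °C) would hydrolyse one ethyl ester without touching the aryl silyl ethers. This gives racemic 2-{[2,4-bis(tert-butyldimethylsilyloxy)-6-methylbenzoyl]oxy}-3-ethoxy-2-methyl-3-oxopropanoic acid F6. Classical resolution by fractional crystallisation of its salts with 1-phenylethanamine (the enantiomer that gives the less soluble salt with the (2R) acid) would provide 1-phenylethylammonium (2R)-2-{[2,4-bis(tert-butyldimethylsilyloxy)-6-methylbenzoyl]oxy}-3-ethoxy-2-methyl-3-oxopropanoate F7, and acidification releases 7. The unwanted enantiomer can be re-esterified with ethanol to achiral 6 and recycled.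

**Step 2.**
- What may go wrong: elimination of HBr from 4 to a methylidenemalonate, followed by conjugate addition of the carboxylate, would give a constitutional isomer. Bromine transfer and carbonate-induced desilylation are further risks.
- Fallback (sets out from 3, returns at 6): the caesium salt 5 is alkylated with diethyl 2-bromomalonate, a secondary bromide without β-hydrogen, to give diethyl 2-{[2,4-bis(tert-butyldimethylsilyloxy)-6-methylbenzoyl]oxy}propanedioate F8. Its acidic malonate C–H is then deprotonated (NaH, THF, 0 °C) and C-methylated with MeI to give 6.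

**Step 7.**
- What may go wrong: methylenation of the electron-rich vinylogous ester carbonyl may be incomplete, and the dienol ether may be lost by protonation, oligomerisation or autoxidation while titanium residues are removed.
- Fallback (sets out from 16, returns at 17): a Peterson olefination. Me3SiCH2Li/CeCl3 (THF, −78 °C) adds 1,2 to the pyranone carbonyl to give 2-[(E)-3,3-dimethoxyprop-1-enyl]-4-[(trimethylsilyl)methyl]-4H-pyran-4-ol F9. KH (THF, 0 °C) then induces syn-elimination of silanolate to give 17 under purely basic conditions, as a solution free of titanium.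

## Further compounds

F1 | step 8 | (Z)-4-(dimethylamino)-3-iodobut-3-en-2-one | CN(C)/C=C(\I)C(C)=O
F2 | step 8 | 5-iodo-2-methyl-4H-pyran-4-one | CC1=CC(=O)C(I)=CO1
F3 | step 8 | 2-[(E)-3,3-dimethoxyprop-1-enyl]-5-iodo-4H-pyran-4-one | COC(OC)/C=C/C1=CC(=O)C(I)=CO1
F4 | step 8 | 2-[(E)-3,3-dimethoxyprop-1-enyl]-5-iodo-4-methylidene-4H-pyran | C=C1C=C(/C=C/C(OC)OC)OC=C1I
F5 | step 8 | ethyl (2R)-2-{[2,4-bis(tert-butyldimethylsilyloxy)-6-methylbenzoyl]oxy}-4-{2-[(E)-3,3-dimethoxyprop-1-enyl]-5-iodo-4H-pyran-4-ylidene}-2-methyl-3-oxobutanoate | CCOC(=O)[C@](C)(OC(=O)c1c(C)cc(O[Si](C)(C)C(C)(C)C)cc1O[Si](C)(C)C(C)(C)C)C(=O)C=C1C=C(/C=C/C(OC)OC)OC=C1I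
F6 | step 3 | racemic 2-{[2,4-bis(tert-butyldimethylsilyloxy)-6-methylbenzoyl]oxy}-3-ethoxy-2-methyl-3-oxopropanoic acid | CCOC(=O)C(C)(OC(=O)c1c(C)cc(O[Si](C)(C)C(C)(C)C)cc1O[Si](C)(C)C(C)(C)C)C(=O)O
F7 | step 3 | 1-phenylethylammonium (2R)-2-{[2,4-bis(tert-butyldimethylsilyloxy)-6-methylbenzoyl]oxy}-3-ethoxy-2-methyl-3-oxopropanoate (one diastereomer; amine stereocentre left unspecified in the SMILES) | CCOC(=O)[C@](C)(OC(=O)c1c(C)cc(O[Si](C)(C)C(C)(C)C)cc1O[Si](C)(C)C(C)(C)C)C(=O)[O-].CC([NH3+])c1ccccc1
F8 | step 2 | diethyl 2-{[2,4-bis(tert-butyldimethylsilyloxy)-6-methylbenzoyl]oxy}propanedioate | CCOC(=O)C(OC(=O)c1c(C)cc(O[Si](C)(C)C(C)(C)C)cc1O[Si](C)(C)C(C)(C)C)C(=O)OCC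
F9 | step 7 | 2-[(E)-3,3-dimethoxyprop-1-enyl]-4-[(trimethylsilyl)methyl]-4H-pyran-4-ol (racemic) | COC(OC)/C=C/C1=CC(O)(C[Si](C)(C)C)C=CO1
A1 | alternative 1 | (R)-7-hydroxy-3-[(E)-3,3-dimethoxyprop-1-enyl]-7-methyl-6H-isochromene-6,8(7H)-dione | O[C@]1(C)C(=O)C=C2C=C(/C=C/C(OC)OC)OC=C2C1=O
A2 | alternative 1 | 6-[(E)-3,3-dimethoxyprop-1-enyl]-4-(2,3-dioxobutylidene)-4H-pyran-3-carbaldehyde | CC(=O)C(=O)C=C1C=C(/C=C/C(OC)OC)OC=C1C=O
A3 | alternative 2 | (7R)-3-[(E)-3-(tert-butyldiphenylsilyloxy)prop-1-enyl]-7-methyl-6,8-dioxo-7,8-dihydro-6H-isochromen-7-yl 2,4-bis(methoxymethoxy)-6-methylbenzoate | Cc1cc(OCOC)cc(OCOC)c1C(=O)O[C@]1(C)C(=O)C=C2C=C(/C=C/CO[Si](c3ccccc3)(c3ccccc3)C(C)(C)C)OC=C2C1=O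
A4 | alternative 2 | 2-hydroxy-1-methyl-6-oxo-4-[(E)-5-(tert-butyldiphenylsilyloxy)-2-oxopent-3-enyl]cyclohexa-2,4-dien-1-yl 2,4-bis(methoxymethoxy)-6-methylbenzoate | Cc1cc(OCOC)cc(OCOC)c1C(=O)OC1(C)C(=O)C=C(CC(=O)/C=C/CO[Si](c2ccccc2)(c2ccccc2)C(C)(C)C)C=C1O
A5 | alternative 3 | (7R)-3-[(E)-3,3-dimethoxyprop-1-enyl]-7-methyl-6,8-dioxo-7,8-dihydro-6H-isochromen-7-yl 2,4-dihydroxy-6-methylbenzoate | Cc1cc(O)cc(O)c1C(=O)O[C@]1(C)C(=O)C=C2C=C(/C=C/C(OC)OC)OC=C2C1=O
A6 | alternative 3 | (7R)-3-[(E)-3,3-dimethoxyprop-1-enyl]-7-methyl-6,8-dioxo-7,8-dihydro-6H-isochromen-7-yl but-2-ynoate | CC#CC(=O)O[C@]1(C)C(=O)C=C2C=C(/C=C/C(OC)OC)OC=C2C1=O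
A7 | alternative 3 | 1,1,3-tris(trimethylsilyloxy)buta-1,3-diene | C=C(O[Si](C)(C)C)C=C(O[Si](C)(C)C)O[Si](C)(C)C
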